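Dusk and midnight differ in c(starting material) by a ratio of 2.31, yet after 3.00 min they read 77.9% and 77.8% of target, while autumn, with half the catalyst, reads 56.7%. So the target curve in percent follows the catalyst charge, and amber, with 2.0 mM in 4 portions, can be read on the dusk and midnight curve. Teal has that charge at once, whereas dusk, midnight and autumn were dosed in portions, so what a single charge does stands outside these readings and the curve gives teal a provisional value.

| setting | dusk | midnight | autumn | teal | amber |
|---|---|---|---|---|---|
| starting material | 0.013 M | 0.030 M | 0.020 M | 0.020 M | 0.020 M |
| catalyst | 2 mM (in portions, 4) | 2 mM (in portions, 4) | 1 mM (in portions, 4) | 2.0 mM | 2.0 mM (in portions, 4) |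
| remark | run made earlier; portions every 3.0 s | run made earlier; portions every 3.0 s | run made earlier; portions every 3.0 s | everything together at the start | the portions of catalyst follow each other after 3.0 s, the first at the start |
| time |  |  |  | 2.0 min | 4.0 min |

| run | time / min | target / % |
|---|---|---|
| dusk | 0.250 | 48.1 |
| dusk | 0.500 | 65.2 |
| dusk | 0.833 | 71.5 |
| dusk | 1.50 | 75.6 |
| dusk | 3.00 | 77.9 |
| midnight | 0.250 | 47.4 |
| midnight | 0.500 | 65.8 |
| midnight | 0.833 | 72.4 |
| midnight | 1.50 | 75.6 |
| midnight | 3.00 | 77.8 |
| autumn | 0.667 | 46.8 |
| autumn | 1.33 | 53.3 |
| autumn | 2.00 | 54.9 |
| autumn | 2.50 | 55.4 |
| autumn | 3.00 | 56.7 |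

(standard deviation of a reading: 0.5 percentage points)

- steps that have been proposed: starting material <-> other conformer; starting material -> uncatalysed product; starting material + catalyst -> catalyst + target; catalyst <-> dormant form; catalyst + other conformer -> catalyst + isomer of the product
- in a conversion other conformer counts as not yet reacted

- which of the two ends with the higher amount of target, in percent of the starting material charged ("neither" if they lie within 2 percentage points) (teal / amber / neither)
- target at the end, in percent of the starting material charged, teal
- target at the end, in percent of the starting material charged, amber

Averaged, that curve stands at 77.8% at 3.00 min. It gains 3.6 percentage points from 0.833 min to 1.50 min, then 2.2 points up to 3.00 min. Carrying the last slope on as a straight line puts amber at 79.3% and the curve at teal's 2.0 min at 76.3%, which are 3 points apart, beyond the margin of 2 points.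

The straight line is the weak link: the slope fell by a factor of 3.65 between the two intervals, whose midpoints lie 1.08 min apart. Read as a gap shrinking in proportion to itself, this gives 0.580 min for the tail's halving time, the time in which the gap between target and the level it heads for is cut in 2. This is a reading, with the scatter of 0.5 points in it.

The last interval then leaves a gap of 0.45 points at 3.00 min, so the level is 78.3%. Amber at 4.0 min reaches 78.2%. At teal's 2.0 min the curve of the portioned runs stands at 76.8%, which serves as the provisional value for teal, with its single charge not reckoned in. The two lie 1.4 points apart, inside the margin, so this reckoning calls it neither.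

The forecast, which differs from this reckoning in its call, gave 76.7% for teal and 79.2% for amber, named amber, and wrote: “Its extra two minutes of tail favour amber”.

The flask gives neither, with teal at 78.9% and amber at 78.4%.

    starting material ⇌ other conformer (K = 0.870, k = 0.00710 /s)
    starting material → uncatalysed product (k = 0.00180 /s)
    starting material + catalyst → catalyst + target (k = 44.0 /M/s)
    catalyst ⇌ dormant form (K = 20.0, k = 0.0490 /s)
    catalyst + other conformer → catalyst + isomer of the product (k = 40.0 /M/s)

Amber lies 0.20 points from its reckoned value, while teal ends 2.1 points above its own; at 2.00 min amber holds 76.2% of target against teal's 78.9%. The halving time serves on the neighbouring flask, amber stopped at 1.0 min. From 3.00 min back to that time the gap grows to 4.9 points, which puts target at 73.4%. That flask holds 73.3%.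

All runs were generated by integration with made-up constants, noise included.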